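## Retrosynthetic overview
1. The ring A prenyl group is cut last. The target comes from the (2S)-8-iodoflavanone and a prenylstannane by base-free Stille coupling, so no acid-sensitive ring A prenylphenol exists earlier in the route.
2. The O–CMe2 bond of ring D and the O1–C2 bond of ring C are cut together, giving an open-chain iodo-prenyl-chalcone. In the forward direction one chiral Brønsted acid closes both rings in one flask and sets C2.
3. The chalcone is cut into 3-iodo-2,4-dihydroxyacetophenone and 4-hydroxy-3-prenylbenzaldehyde (Claisen–Schmidt).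
4. The iodoketone comes from 2,4-dihydroxyacetophenone (C3 iodination). The aldehyde comes from 4-hydroxybenzaldehyde and prenyl bromide (ortho C-prenylation).
5. Ring order: aromatic rings A and B are bought. Ring D, then ring C, form in the same operation (step 4).

Assumption: IDPi means a BINOL-derived imidodiphosphorimidate Brønsted acid, obtained separately and not counted as a step; its sense of induction cannot be predicted safely, so the antipode that delivers 2S is fixed in a test run.

## Route

Step 1
Reactants: 1 2,4-dihydroxyacetophenone
Product: 2 1-(2,4-dihydroxy-3-iodophenyl)ethan-1-one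
Conditions: I2 (0.4 equiv), HIO3 (0.2 equiv), EtOH/H2O, 35–40 °C, 2 h
Reagents that add atoms: iodine, [I][I]; iodic acid, OI(=O)=O
Why: Electrophilic aromatic iodination: the hydrogen bond between the 2-OH and the carbonyl fixes the ring so that C3, ortho to both hydroxyls, is the most nucleophilic carbon, and HIO3 re-oxidises the iodide formed so that all iodine ends up in the product and over-iodination is limited by stoichiometry.

Step 2
Reactants: 3 4-hydroxybenzaldehyde; 4 prenyl bromide (1-bromo-3-methylbut-2-ene)
Product: 5 4-hydroxy-3-(3-methylbut-2-en-1-yl)benzaldehyde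
Conditions: KOH (1.1 equiv, 10 % aq.), rt, 24 h; chromatography
Reagents that add atoms: none
Why: Ortho C-alkylation of an ambident phenoxide: in water the phenoxide oxygen is strongly solvated, so the soft allylic bromide is attacked in part by the ortho carbon (para is blocked by CHO) with SN2 regiochemistry, and the O-prenyl ether by-product is removed by chromatography (expect 35–45 %).

Step 3
Reactants: 2 1-(2,4-dihydroxy-3-iodophenyl)ethan-1-one; 5 4-hydroxy-3-(3-methylbut-2-en-1-yl)benzaldehyde
Product: 6 (E)-1-(2,4-dihydroxy-3-iodophenyl)-3-[4-hydroxy-3-(3-methylbut-2-en-1-yl)phenyl]prop-2-en-1-one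
Conditions: KOH (50 % aq., excess), EtOH, N2, rt to 40 °C, 48 h; cold dilute acid to pH 4
Reagents that add atoms: none
Why: Claisen–Schmidt (crossed aldol) condensation: only the methyl ketone can enolise and the aldehyde has no α-hydrogens, E1cB loss of hydroxide gives the E-enone alone, the polyphenoxide stays ring-open in strong base, and the prenyl alkene and the carbon-iodine bond are inert to hydroxide.

Step 4 (key step)
Reactants: 6 (E)-1-(2,4-dihydroxy-3-iodophenyl)-3-[4-hydroxy-3-(3-methylbut-2-en-1-yl)phenyl]prop-2-en-1-one
Product: 8 (2S)-7-hydroxy-8-iodo-2-(2,2-dimethylchroman-6-yl)chroman-4-one, via chroman chalcone 7 (not isolated)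
Conditions: IDPi (3,3'-aryl = 3,5-(CF3)2C6H3, N-SO2CF3; 5 mol %, antipode chosen for the 2S product), 4 Å MS, ClCH2CH2Cl (0.05 M), 45 °C, ca. 48 h, stopped at ca. 85 % conversion; silica plug, open chalcone recycled, recrystallisation (EtOAc/heptane) to raise ee
Reagents that add atoms: none
Why: Proposed new method: the strong confined acid first protonates the trisubstituted prenyl alkene in the Markovnikov sense and the neighbouring ring B phenol traps the tertiary cation to close ring D (no stereocentre; closest known types are the acid cyclisation of o-prenylphenols to 2,2-dimethylchromans and the IDPi-catalysed intramolecular hydroalkoxylation of unactivated alkenes), then the same acid protonates the enone carbonyl of 7 and the 2'-OH adds 6-endo-trig to one face of the β-carbon inside the chiral contact ion pair while the anion takes up the phenol proton, which closes ring C and sets C2 as S (closest known types are the acid-catalysed 2'-hydroxychalcone-to-flavanone isomerisation and the chiral Brønsted acid-catalysed intramolecular hetero-Michael cyclisation of 2'-aminochalcones); closing ring D first removes the free ring B phenol that would allow racemisation through a p-quinone methide, acid catalysis avoids the catalyst quenching that the acidic 4'-OH would cause with chiral bases, and the heavy iodine atom lets the 2S configuration be confirmed by X-ray.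

Step 5
Reactants: 8 (2S)-7-hydroxy-8-iodo-2-(2,2-dimethylchroman-6-yl)chroman-4-one; 9 tributyl(3-methylbut-2-en-1-yl)stannane
Product: 10 euchrenone a17, (2S)-7-hydroxy-8-(3-methylbut-2-en-1-yl)-2-(2,2-dimethylchroman-6-yl)chroman-4-one
Conditions: 9 (1.5 equiv), Pd2(dba)3 (2.5 mol %), AsPh3 (20 mol %), degassed amine-free DMF, 60 °C, 12 h, dark
Reagents that add atoms: none
Why: Stille cross-coupling: zerovalent palladium inserts into the carbon-iodine bond, the allylic stannane transmetalates and reductive elimination from the η3-prenyl(aryl)palladium takes place at the unsubstituted terminus to give the linear prenyl group, while the neutral, base-free and acid-free medium leaves the C2 stereocentre (no retro-oxa-Michael), the free 7-OH and the new o-prenylphenol untouched.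

## Compound list
1 | 2,4-dihydroxyacetophenone | CC(=O)c1ccc(O)cc1O | starting material
2 | 1-(2,4-dihydroxy-3-iodophenyl)ethan-1-one | Ic1c(O)ccc(C(C)=O)c1O | intermediate
3 | 4-hydroxybenzaldehyde | O=Cc1ccc(O)cc1 | starting material
4 | prenyl bromide (1-bromo-3-methylbut-2-ene) | CC(C)=CCBr | starting material
5 | 4-hydroxy-3-(3-methylbut-2-en-1-yl)benzaldehyde | CC(C)=CCc1cc(C=O)ccc1O | intermediate
6 | (E)-1-(2,4-dihydroxy-3-iodophenyl)-3-[4-hydroxy-3-(3-methylbut-2-en-1-yl)phenyl]prop-2-en-1-one | Ic1c(O)ccc(C(=O)/C=C/c2ccc(O)c(CC=C(C)C)c2)c1O | intermediate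
7 | (E)-1-(2,4-dihydroxy-3-iodophenyl)-3-(2,2-dimethylchroman-6-yl)prop-2-en-1-one | Ic1c(O)ccc(C(=O)/C=C/c2ccc3OC(C)(C)CCc3c2)c1O | intermediate
8 | (2S)-7-hydroxy-8-iodo-2-(2,2-dimethylchroman-6-yl)chroman-4-one | Ic1c(O)ccc2c1O[C@H](c1ccc3c(c1)CCC(C)(C)O3)CC2=O | intermediate
9 | tributyl(3-methylbut-2-en-1-yl)stannane | CCCC[Sn](CCCC)(CCCC)CC=C(C)C | starting material
10 | euchrenone a17, (2S)-7-hydroxy-8-(3-methylbut-2-en-1-yl)-2-(2,2-dimethylchroman-6-yl)chroman-4-one | CC(C)=CCc1c(O)ccc2c1O[C@H](c1ccc3c(c1)CCC(C)(C)O3)CC2=O | target

## Step count and risks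
Total steps: 5. Longest linear sequence: 4 (steps 1, 3, 4, 5 or steps 2, 3, 4, 5).

**Most likely to fail, first: step 4.** The ring C closure is reversible, so ee erodes near equilibrium. The doubly donor-stabilised enone may also close slowly, and ipso-protonation could cost some iodine.
- The fallback sets out from 6 and comes back to the route at 8. It gives up catalyst control in the cascade and resolves afterwards.
- p-TsOH·H2O (20 mol %) in toluene at 80 °C closes the same two rings without stereocontrol. This gives racemic 7-hydroxy-8-iodo-2-(2,2-dimethylchroman-6-yl)chroman-4-one F1.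
- Kinetic resolution follows by asymmetric transfer hydrogenation with RuCl(p-cymene)[(R,R)-TsDPEN] and HCO2H/Et3N in EtOAc at rt, run to about 52 % conversion.
- The 2R enantiomer is reduced to (2R,4R)-8-iodo-2-(2,2-dimethylchroman-6-yl)chroman-4,7-diol F2.
- The slow-reacting 2S ketone 8 is separated by chromatography.

**Second: step 5.** The iodide is flanked by two oxygen substituents. The prenylstannane may transfer slowly or give some reverse-prenyl (γ) product.
- The fallback sets out from 8 and comes back to the route at 10. It builds the trisubstituted alkene by metathesis instead of transferring it whole.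
- Allyltributylstannane under the same palladium system has no α/γ ambiguity. It gives (2S)-8-allyl-7-hydroxy-2-(2,2-dimethylchroman-6-yl)chroman-4-one F3.
- Cross-metathesis with excess 2-methylbut-2-ene and the second-generation Grubbs catalyst (H2IMes)(PCy3)Cl2Ru=CHPh in CH2Cl2 at 40 °C converts the allyl group into the prenyl group of 10.

**Third: step 3.** Both partners are electron-rich polyphenoxides in strong base, so enolisation and addition are slow and the yield may be poor.
- The fallback sets out from 2 and comes back to the route at 6. It replaces enolate chemistry by a Wittig olefination that tolerates free phenols.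
- CuBr2 (2 equiv) in refluxing EtOAc/CHCl3 gives 2-bromo-1-(2,4-dihydroxy-3-iodophenyl)ethan-1-one F4.
- PPh3 in THF at rt gives [2-(2,4-dihydroxy-3-iodophenyl)-2-oxoethyl]triphenylphosphonium bromide F5.
- One equivalent of aq. NaOH in CH2Cl2 at 0 °C gives the stabilised ylide 1-(2,4-dihydroxy-3-iodophenyl)-2-(triphenyl-λ5-phosphanylidene)ethan-1-one F6.
- Heating this ylide with 5 in refluxing toluene gives the E-chalcone 6.

## Further compounds
F1 | step 4 | racemic 7-hydroxy-8-iodo-2-(2,2-dimethylchroman-6-yl)chroman-4-one | Ic1c(O)ccc2c1OC(c1ccc3c(c1)CCC(C)(C)O3)CC2=O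
F2 | step 4 | (2R,4R)-8-iodo-2-(2,2-dimethylchroman-6-yl)chroman-4,7-diol | Ic1c(O)ccc2c1O[C@@H](c1ccc3c(c1)CCC(C)(C)O3)C[C@H]2O
F3 | step 5 | (2S)-8-allyl-7-hydroxy-2-(2,2-dimethylchroman-6-yl)chroman-4-one | C=CCc1c(O)ccc2c1O[C@H](c1ccc3c(c1)CCC(C)(C)O3)CC2=O
F4 | step 3 | 2-bromo-1-(2,4-dihydroxy-3-iodophenyl)ethan-1-one | Ic1c(O)ccc(C(=O)CBr)c1O
F5 | step 3 | [2-(2,4-dihydroxy-3-iodophenyl)-2-oxoethyl]triphenylphosphonium bromide | Ic1c(O)ccc(C(=O)C[P+](c2ccccc2)(c2ccccc2)c2ccccc2)c1O.[Br-]
F6 | step 3 | 1-(2,4-dihydroxy-3-iodophenyl)-2-(triphenyl-λ5-phosphanylidene)ethan-1-one | Ic1c(O)ccc(C(=O)C=P(c2ccccc2)(c2ccccc2)c2ccccc2)c1O
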